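## Retrosynthetic overview

1. The 8-OH is unmasked last from MOM ether 24. Compound 24 is cut at the C2–C3 bond of both 2,2-dimethyl-2H-pyran rings, giving the open biphenyl 21, which carries on each benzene ring an O–C(CH3)2–CO2N(phthaloyl) unit ortho to a vinyl group. Both pyran rings are closed last, in one operation, by a twofold decarboxylative photo-Heck cyclisation.
2. 21 comes from biaryl dialdehyde 12 by twofold Wittig methylenation, saponification and N-hydroxyphthalimide esterification. 12 comes from Suzuki coupling of ring A bromide 6 with ring B boronate 11, so the biaryl bond precedes both pyran rings.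
3. 6 derives from 5-bromo-2-hydroxybenzaldehyde (allylation, Claisen rearrangement, cross-metathesis to prenyl, O-alkylation with ethyl 2-bromo-2-methylpropanoate). 11 derives from 5-bromo-2-hydroxy-3-methoxybenzaldehyde (demethylation, selective MOM protection, the same O-alkylation, borylation).
4. Enabling feature: in each pyran ring, C2 is a fully substituted carbon bonded to the ring oxygen O1 and two methyl groups, so it becomes a stabilised, nucleophilic tertiary α-aryloxy radical once an attached carboxyl group is expelled. C3=C4 is a styrene-type alkene conjugated with the benzene ring at C4a (ortho to O1), so an ortho vinyl group is a matched acceptor whose terminal carbon becomes C3 and whose benzylic C4 radical is converted into the ring alkene.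

Key step: step 13

Remark on the chemistry: the target is achiral (no stereocentre; both ring alkenes are cis by ring constraint), so no step has to set configuration.

## Route

Step 1
Reactants: 1 5-bromo-2-hydroxybenzaldehyde
Product: 2 5-bromo-2-(prop-2-en-1-yloxy)benzaldehyde
Conditions: allyl bromide, K2CO3, DMF, 25 °C
Reagents that add atoms: allyl bromide (C=CCBr)
Why: Williamson etherification of the acidic salicylaldehyde phenoxide with a primary allylic bromide should be fast and O-selective.

Step 2
Reactants: 2 5-bromo-2-(prop-2-en-1-yloxy)benzaldehyde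
Product: 4 5-bromo-2-hydroxy-3-(prop-2-en-1-yl)benzaldehyde, via ortho-dienone 3 (not isolated)
Conditions: N,N-diethylaniline, 200 °C, argon
Reagents that add atoms: none
Why: The aromatic Claisen rearrangement ([3,3]-sigmatropic) can deliver the allyl group only to C3, the single free ortho position (para is blocked by bromine), and dienone 3 tautomerises to the phenol.

Step 3
Reactants: 4 5-bromo-2-hydroxy-3-(prop-2-en-1-yl)benzaldehyde
Product: 5 5-bromo-2-hydroxy-3-(3-methylbut-2-en-1-yl)benzaldehyde
Conditions: second-generation Grubbs catalyst RuCl2(=CHPh)(PCy3)(H2IMes) (5 mol %), 2-methylbut-2-ene (excess), CH2Cl2, 40 °C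
Reagents that add atoms: 2-methylbut-2-ene (CC=C(C)C)
Why: Olefin cross-metathesis of a terminal allyl arene with excess 2-methylbut-2-ene should convert allyl into prenyl with loss of propene, and the catalyst tolerates phenol, aldehyde and aryl bromide.

Step 4
Reactants: 5 5-bromo-2-hydroxy-3-(3-methylbut-2-en-1-yl)benzaldehyde
Product: 6 ethyl 2-[4-bromo-2-formyl-6-(3-methylbut-2-en-1-yl)phenoxy]-2-methylpropanoate
Conditions: ethyl 2-bromo-2-methylpropanoate (3 equiv), Cs2CO3 (2 equiv), DMF, 60 °C
Reagents that add atoms: ethyl 2-bromo-2-methylpropanoate (CCOC(=O)C(C)(C)Br)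
Why: Williamson-type O-alkylation of the caesium phenoxide with the tertiary α-bromo ester is the standard entry to aryloxyisobutyrates, and excess bromide compensates for competing elimination to ethyl methacrylate.

Step 5
Reactants: 7 5-bromo-2-hydroxy-3-methoxybenzaldehyde
Product: 8 5-bromo-2,3-dihydroxybenzaldehyde
Conditions: BBr3, CH2Cl2, −78 °C to 25 °C; then H2O
Reagents that add atoms: none
Why: Lewis-acid ether cleavage with BBr3 should remove the aryl methyl group by bromide attack on the boron-complexed ether, leaving aldehyde and aryl bromide untouched.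

Step 6
Reactants: 8 5-bromo-2,3-dihydroxybenzaldehyde
Product: 9 5-bromo-2-hydroxy-3-(methoxymethoxy)benzaldehyde
Conditions: NaH (2.2 equiv), DMSO–THF, 0 °C; chloromethyl methyl ether (1.0 equiv); then aq. NH4Cl
Reagents that add atoms: chloromethyl methyl ether (COCCl)
Why: In this regioselective Williamson-type alkylation of the catecholate dianion, the 2-oxide is stabilised by conjugation and chelation with the formyl group, so the more basic 3-oxide should take up the single equivalent of electrophile.

Step 7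
Reactants: 9 5-bromo-2-hydroxy-3-(methoxymethoxy)benzaldehyde
Product: 10 ethyl 2-[4-bromo-2-formyl-6-(methoxymethoxy)phenoxy]-2-methylpropanoate
Conditions: ethyl 2-bromo-2-methylpropanoate (3 equiv), Cs2CO3 (2 equiv), DMF, 60 °C
Reagents that add atoms: ethyl 2-bromo-2-methylpropanoate (CCOC(=O)C(C)(C)Br)
Why: The same Williamson-type O-alkylation as in step 4 should work on the only free phenol, and the MOM acetal is stable to carbonate base.

Step 8
Reactants: 10 ethyl 2-[4-bromo-2-formyl-6-(methoxymethoxy)phenoxy]-2-methylpropanoate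
Product: 11 ethyl 2-[2-formyl-6-(methoxymethoxy)-4-(4,4,5,5-tetramethyl-1,3,2-dioxaborolan-2-yl)phenoxy]-2-methylpropanoate
Conditions: bis(pinacolato)diboron, Pd(dppf)Cl2 (5 mol %), KOAc (3 equiv), 1,4-dioxane, 90 °C
Reagents that add atoms: bis(pinacolato)diboron (CC1(C)OB(OC1(C)C)B1OC(C)(C)C(C)(C)O1)
Why: Miyaura borylation of the unhindered aryl bromide with the weak base KOAc tolerates aldehyde, ester and acetal and avoids homocoupling.

Step 9
Reactants: 6 ethyl 2-[4-bromo-2-formyl-6-(3-methylbut-2-en-1-yl)phenoxy]-2-methylpropanoate; 11 ethyl 2-[2-formyl-6-(methoxymethoxy)-4-(4,4,5,5-tetramethyl-1,3,2-dioxaborolan-2-yl)phenoxy]-2-methylpropanoate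
Product: 12 diethyl 2,2'-{[3,3'-diformyl-5-(methoxymethoxy)-5'-(3-methylbut-2-en-1-yl)biphenyl-4,4'-diyl]bis(oxy)}bis(2-methylpropanoate)
Conditions: Pd(dppf)Cl2 (5 mol %), K3PO4 (3 equiv), 1,4-dioxane–H2O (5:1), 80 °C
Reagents that add atoms: none
Why: Suzuki–Miyaura cross-coupling between an aryl bromide and an aryl boronate that both have hydrogen at the flanking positions should build the biaryl bond, and the hindered esters survive aqueous phosphate.

Step 10
Reactants: 12 diethyl 2,2'-{[3,3'-diformyl-5-(methoxymethoxy)-5'-(3-methylbut-2-en-1-yl)biphenyl-4,4'-diyl]bis(oxy)}bis(2-methylpropanoate)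
Product: 15 diethyl 2,2'-{[3,3'-diethenyl-5-(methoxymethoxy)-5'-(3-methylbut-2-en-1-yl)biphenyl-4,4'-diyl]bis(oxy)}bis(2-methylpropanoate), via ring-A-vinyl monoaldehyde 13 (not isolated), via ring-B-vinyl monoaldehyde 14 (not isolated)
Conditions: Ph3PCH3Br (3.0 equiv), KOtBu (2.8 equiv), THF, 0 °C to 25 °C
Reagents that add atoms: methyltriphenylphosphonium bromide (C[P+](c1ccccc1)(c1ccccc1)c1ccccc1.[Br-])
Why: Wittig methylenation with the non-stabilised ylide should convert both aryl aldehydes into vinyl groups, while the α,α-disubstituted esters are too hindered to be attacked.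

Step 11
Reactants: 15 diethyl 2,2'-{[3,3'-diethenyl-5-(methoxymethoxy)-5'-(3-methylbut-2-en-1-yl)biphenyl-4,4'-diyl]bis(oxy)}bis(2-methylpropanoate)
Product: 18 2,2'-{[3,3'-diethenyl-5-(methoxymethoxy)-5'-(3-methylbut-2-en-1-yl)biphenyl-4,4'-diyl]bis(oxy)}bis(2-methylpropanoic acid), via ring-A monoacid 16 (not isolated), via ring-B monoacid 17 (not isolated)
Conditions: LiOH·H2O (6 equiv), THF–EtOH–H2O, 50 °C; then 1 M HCl to pH 4, 0 °C
Reagents that add atoms: lithium hydroxide ([Li+].[OH-])
Why: Saponification of both ethyl esters by hydroxide addition–elimination is routine for aryloxyisobutyrates, and the cold, mildly acidic work-up keeps the MOM acetal.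

Step 12
Reactants: 18 2,2'-{[3,3'-diethenyl-5-(methoxymethoxy)-5'-(3-methylbut-2-en-1-yl)biphenyl-4,4'-diyl]bis(oxy)}bis(2-methylpropanoic acid)
Product: 21 bis(1,3-dioxoisoindolin-2-yl) 2,2'-{[3,3'-diethenyl-5-(methoxymethoxy)-5'-(3-methylbut-2-en-1-yl)biphenyl-4,4'-diyl]bis(oxy)}bis(2-methylpropanoate), via ring-A mono(phthalimidoyl) ester 19 (not isolated), via ring-B mono(phthalimidoyl) ester 20 (not isolated)
Conditions: N-hydroxyphthalimide (2.4 equiv), N,N'-diisopropylcarbodiimide (2.4 equiv), DMAP (10 mol %), CH2Cl2, 0 °C to 25 °C, dark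
Reagents that add atoms: N-hydroxyphthalimide (O=C1c2ccccc2C(=O)N1O)
Why: Carbodiimide (Steglich-type) esterification with N-hydroxyphthalimide should give the redox-active esters, as is standard even for tertiary acids.

Step 13
Reactants: 21 bis(1,3-dioxoisoindolin-2-yl) 2,2'-{[3,3'-diethenyl-5-(methoxymethoxy)-5'-(3-methylbut-2-en-1-yl)biphenyl-4,4'-diyl]bis(oxy)}bis(2-methylpropanoate)
Product: 24 8-(methoxymethoxy)-2,2,2',2'-tetramethyl-8'-(3-methylbut-2-en-1-yl)-2H,2'H-6,6'-bichromene, via ring-A-closed monoester 22 (not isolated), via ring-B-closed monoester 23 (not isolated)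
Conditions: Pd(PPh3)2Cl2 (10 mol %), Xantphos (12 mol %), KOAc (0.2 equiv), DMA (0.02 M), 450 nm LEDs, 25 °C, argon
Reagents that add atoms: none
Why: Blue-light-excited zerovalent palladium (formed in situ, Xantphos-ligated) transfers one electron to each N-acyloxyphthalimide, which loses phthalimide anion and CO2 to leave the tertiary α-aryloxy radical at C2 next to monovalent palladium; this radical adds to the terminal carbon of the ortho vinyl group (the new C2–C3 bond), the benzylic C4 radical is captured by palladium, and β-hydride elimination from C3 with proton transfer to the phthalimide anion gives the C3=C4 alkene and returns zerovalent palladium. The closest known reaction type is the visible-light palladium-catalysed decarboxylative Heck reaction of tertiary and α-heteroatom N-acyloxyphthalimides with vinylarenes, together with endo-selective radical-type alkyl Heck cyclisations. Each of the two pyran rings is closed in the 6-endo-trig mode, ring A and ring B independently and in either order (22 or 23 on the way). No stereocentre is created and the new ring alkenes are cis by ring constraint. The step needs endo over 5-exo closure, which the styrene polarisation secures (attack at the unsubstituted terminus gives a benzylic radical, attack at C4 would give a primary radical), preference for the vinyl group over the prenyl alkene of ring A, secured by the far slower addition of a tertiary radical to a trisubstituted unactivated alkene, and alkene placement at C3=C4, fixed because C3 carries the only β-hydrogens next to C4. High dilution should suppress intermolecular addition to the product alkenes.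

Step 14
Reactants: 24 8-(methoxymethoxy)-2,2,2',2'-tetramethyl-8'-(3-methylbut-2-en-1-yl)-2H,2'H-6,6'-bichromene
Product: 25 2,2,2',2'-tetramethyl-8'-(3-methylbut-2-en-1-yl)-2H,2'H-[6,6'-bichromen]-8-ol
Conditions: 3 M aq. HCl (5 equiv), MeOH–THF (1:1), 40 °C
Reagents that add atoms: none
Why: Acid-catalysed acetal exchange (MOM methanolysis) should free the phenol, while the chromene alkenes and the prenyl group, which has no free ortho hydroxyl to cyclise onto, tolerate dilute acid at this temperature.

## Compound list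

1 | 5-bromo-2-hydroxybenzaldehyde | O=Cc1cc(Br)ccc1O | starting material
2 | 5-bromo-2-(prop-2-en-1-yloxy)benzaldehyde | O=Cc1cc(Br)ccc1OCC=C | intermediate
3 | 4-bromo-2-formyl-6-(prop-2-en-1-yl)cyclohexa-2,4-dien-1-one (racemic ortho-dienone, not isolated) | O=CC1=CC(Br)=CC(CC=C)C1=O | intermediate
4 | 5-bromo-2-hydroxy-3-(prop-2-en-1-yl)benzaldehyde | O=Cc1cc(Br)cc(CC=C)c1O | intermediate
5 | 5-bromo-2-hydroxy-3-(3-methylbut-2-en-1-yl)benzaldehyde | O=Cc1cc(Br)cc(CC=C(C)C)c1O | intermediate
6 | ethyl 2-[4-bromo-2-formyl-6-(3-methylbut-2-en-1-yl)phenoxy]-2-methylpropanoate | CCOC(=O)C(C)(C)Oc1c(C=O)cc(Br)cc1CC=C(C)C | intermediate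
7 | 5-bromo-2-hydroxy-3-methoxybenzaldehyde | COc1cc(Br)cc(C=O)c1O | starting material
8 | 5-bromo-2,3-dihydroxybenzaldehyde | Oc1cc(Br)cc(C=O)c1O | intermediate
9 | 5-bromo-2-hydroxy-3-(methoxymethoxy)benzaldehyde | COCOc1cc(Br)cc(C=O)c1O | intermediate
10 | ethyl 2-[4-bromo-2-formyl-6-(methoxymethoxy)phenoxy]-2-methylpropanoate | CCOC(=O)C(C)(C)Oc1c(C=O)cc(Br)cc1OCOC | intermediate
11 | ethyl 2-[2-formyl-6-(methoxymethoxy)-4-(4,4,5,5-tetramethyl-1,3,2-dioxaborolan-2-yl)phenoxy]-2-methylpropanoate | CCOC(=O)C(C)(C)Oc1c(C=O)cc(B2OC(C)(C)C(C)(C)O2)cc1OCOC | intermediate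
12 | biaryl dialdehyde diester: diethyl 2,2'-{[3,3'-diformyl-5-(methoxymethoxy)-5'-(3-methylbut-2-en-1-yl)biphenyl-4,4'-diyl]bis(oxy)}bis(2-methylpropanoate) | CCOC(=O)C(C)(C)Oc1c(C=O)cc(-c2cc(C=O)c(OC(C)(C)C(=O)OCC)c(OCOC)c2)cc1CC=C(C)C | intermediate
13 | ring-A-vinyl monoaldehyde (ring A ethenyl, ring B formyl; not isolated) | CCOC(=O)C(C)(C)Oc1c(C=C)cc(-c2cc(C=O)c(OC(C)(C)C(=O)OCC)c(OCOC)c2)cc1CC=C(C)C | intermediate
14 | ring-B-vinyl monoaldehyde (ring A formyl, ring B ethenyl; not isolated) | CCOC(=O)C(C)(C)Oc1c(C=O)cc(-c2cc(C=C)c(OC(C)(C)C(=O)OCC)c(OCOC)c2)cc1CC=C(C)C | intermediate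
15 | bis-styrene diester: diethyl 2,2'-{[3,3'-diethenyl-5-(methoxymethoxy)-5'-(3-methylbut-2-en-1-yl)biphenyl-4,4'-diyl]bis(oxy)}bis(2-methylpropanoate) | CCOC(=O)C(C)(C)Oc1c(C=C)cc(-c2cc(C=C)c(OC(C)(C)C(=O)OCC)c(OCOC)c2)cc1CC=C(C)C | intermediate
16 | ring-A monoacid (ring A acid, ring B ethyl ester; not isolated) | OC(=O)C(C)(C)Oc1c(C=C)cc(-c2cc(C=C)c(OC(C)(C)C(=O)OCC)c(OCOC)c2)cc1CC=C(C)C | intermediate
17 | ring-B monoacid (ring A ethyl ester, ring B acid; not isolated) | CCOC(=O)C(C)(C)Oc1c(C=C)cc(-c2cc(C=C)c(OC(C)(C)C(O)=O)c(OCOC)c2)cc1CC=C(C)C | intermediate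
18 | bis-styrene diacid: 2,2'-{[3,3'-diethenyl-5-(methoxymethoxy)-5'-(3-methylbut-2-en-1-yl)biphenyl-4,4'-diyl]bis(oxy)}bis(2-methylpropanoic acid) | OC(=O)C(C)(C)Oc1c(C=C)cc(-c2cc(C=C)c(OC(C)(C)C(O)=O)c(OCOC)c2)cc1CC=C(C)C | intermediate
19 | ring-A mono(phthalimidoyl) ester (ring B still acid; not isolated) | O=C(ON1C(=O)c2ccccc2C1=O)C(C)(C)Oc1c(C=C)cc(-c2cc(C=C)c(OC(C)(C)C(O)=O)c(OCOC)c2)cc1CC=C(C)C | intermediate
20 | ring-B mono(phthalimidoyl) ester (ring A still acid; not isolated) | OC(=O)C(C)(C)Oc1c(C=C)cc(-c2cc(C=C)c(OC(C)(C)C(=O)ON3C(=O)c4ccccc4C3=O)c(OCOC)c2)cc1CC=C(C)C | intermediate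
21 | bis(N-acyloxyphthalimide): bis(1,3-dioxoisoindolin-2-yl) 2,2'-{[3,3'-diethenyl-5-(methoxymethoxy)-5'-(3-methylbut-2-en-1-yl)biphenyl-4,4'-diyl]bis(oxy)}bis(2-methylpropanoate) | O=C(ON1C(=O)c2ccccc2C1=O)C(C)(C)Oc1c(C=C)cc(-c2cc(C=C)c(OC(C)(C)C(=O)ON3C(=O)c4ccccc4C3=O)c(OCOC)c2)cc1CC=C(C)C | intermediate
22 | ring-A-closed monoester (ring A chromene, ring B open phthalimidoyl ester; not isolated) | CC(C)=CCc1cc(-c2cc(C=C)c(OC(C)(C)C(=O)ON3C(=O)c4ccccc4C3=O)c(OCOC)c2)cc2c1OC(C)(C)C=C2 | intermediate
23 | ring-B-closed monoester (ring B chromene, ring A open phthalimidoyl ester; not isolated) | O=C(ON1C(=O)c2ccccc2C1=O)C(C)(C)Oc1c(C=C)cc(-c2cc(OCOC)c3c(c2)C=CC(C)(C)O3)cc1CC=C(C)C | intermediate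
24 | 8-(methoxymethoxy)-2,2,2',2'-tetramethyl-8'-(3-methylbut-2-en-1-yl)-2H,2'H-6,6'-bichromene | CC(C)=CCc1cc(-c2cc(OCOC)c3c(c2)C=CC(C)(C)O3)cc2c1OC(C)(C)C=C2 | intermediate
25 | 2,2,2',2'-tetramethyl-8'-(3-methylbut-2-en-1-yl)-2H,2'H-[6,6'-bichromen]-8-ol (CNP0158232.0) | CC(C)=CCc1cc(-c2cc(O)c3c(c2)C=CC(C)(C)O3)cc2c1OC(C)(C)C=C2 | target

## Step count and risks

Total step count: 14. Longest linear sequence: 10 steps (steps 1–4 or steps 5–8, then steps 9–14).

Steps most likely to fail:

1. Step 13. What may go wrong: loss of a β-hydrogen from the tertiary radical–palladium pair (desaturation to isopropenyl ethers) or exo-mode closure may outrun the 6-endo closure, and the sequence may stall after the first ring. Fallback (ring closure at C3=C4 by metathesis instead of at C2–C3 by radical addition): it sets out from 15. Reduction of both α-aryloxy esters with i-Bu2AlH (CH2Cl2, −78 °C) should give the bis-aldehyde 2,2'-{[3,3'-diethenyl-5-(methoxymethoxy)-5'-(3-methylbut-2-en-1-yl)biphenyl-4,4'-diyl]bis(oxy)}bis(2-methylpropanal) F1. Wittig methylenation (Ph3PCH3Br, KOtBu, THF) should then give the bis(1,1-dimethylallyl) aryl ether 3,3'-diethenyl-5-(methoxymethoxy)-4,4'-bis[(2-methylbut-3-en-2-yl)oxy]-5'-(3-methylbut-2-en-1-yl)biphenyl F2, in which Claisen rearrangement is blocked because every ortho and para position is substituted. Twofold ring-closing metathesis of each allyl ether with its ortho vinyl group (second-generation Grubbs catalyst RuCl2(=CHPh)(PCy3)(H2IMes), CH2Cl2, 40 °C, loss of ethene) should come back to the route at 24.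

2. Step 4. What may go wrong: elimination of the tertiary bromide to ethyl methacrylate may outrun substitution at the doubly ortho-substituted phenoxide. Fallback (Bargellini construction of the hindered ether after the aldehyde has become the vinyl group): it sets out from 5. Wittig methylenation with excess ylide should give 4-bromo-2-ethenyl-6-(3-methylbut-2-en-1-yl)phenol F3. A Bargellini reaction (1,1,1-trichloro-2-methylpropan-2-ol, powdered NaOH, acetone, 0 °C to 25 °C), in which the phenoxide opens a gem-dichloroepoxide at its tertiary carbon, should give 2-[4-bromo-2-ethenyl-6-(3-methylbut-2-en-1-yl)phenoxy]-2-methylpropanoic acid F4. Esterification (EtI, K2CO3, DMF) should give ethyl 2-[4-bromo-2-ethenyl-6-(3-methylbut-2-en-1-yl)phenoxy]-2-methylpropanoate F5. Suzuki coupling of F5 with boronate 11 under the conditions of step 9 should come back to the route at 13, which is then methylenated to 15 under the conditions of step 10.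

3. Step 6. What may go wrong: alkylation at the wrong phenolic oxygen, or at both. Fallback (protect both, then remove one selectively): it sets out from 8. Exhaustive protection (NaH 3 equiv, chloromethyl methyl ether 2.5 equiv, DMF) should give 5-bromo-2,3-bis(methoxymethoxy)benzaldehyde F6. Chelation-directed cleavage of only the acetal ortho to the formyl group (MgBr2·OEt2, Et2O–CH2Cl2, 25 °C) should come back to the route at 9.

Further compounds
F1 | step 13 | 2,2'-{[3,3'-diethenyl-5-(methoxymethoxy)-5'-(3-methylbut-2-en-1-yl)biphenyl-4,4'-diyl]bis(oxy)}bis(2-methylpropanal) | O=CC(C)(C)Oc1c(C=C)cc(-c2cc(C=C)c(OC(C)(C)C=O)c(OCOC)c2)cc1CC=C(C)C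
F2 | step 13 | 3,3'-diethenyl-5-(methoxymethoxy)-4,4'-bis[(2-methylbut-3-en-2-yl)oxy]-5'-(3-methylbut-2-en-1-yl)biphenyl | C=CC(C)(C)Oc1c(C=C)cc(-c2cc(C=C)c(OC(C)(C)C=C)c(OCOC)c2)cc1CC=C(C)C
F3 | step 4 | 4-bromo-2-ethenyl-6-(3-methylbut-2-en-1-yl)phenol | C=Cc1cc(Br)cc(CC=C(C)C)c1O
F4 | step 4 | 2-[4-bromo-2-ethenyl-6-(3-methylbut-2-en-1-yl)phenoxy]-2-methylpropanoic acid | OC(=O)C(C)(C)Oc1c(C=C)cc(Br)cc1CC=C(C)C
F5 | step 4 | ethyl 2-[4-bromo-2-ethenyl-6-(3-methylbut-2-en-1-yl)phenoxy]-2-methylpropanoate | CCOC(=O)C(C)(C)Oc1c(C=C)cc(Br)cc1CC=C(C)C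
F6 | step 6 | 5-bromo-2,3-bis(methoxymethoxy)benzaldehyde | COCOc1cc(Br)cc(C=O)c1OCOC
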